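## Retrosynthetic overview

- Target ⇐ C‑desilylation ⇐ Z‑selective enyne cross‑metathesis (C3=C4) on an (E)‑2‑(but‑3‑enylidene) bicycle; locants C1–C15 follow the target chain from the alkyne end.
- Bicycle ⇐ one‑flask bicyclization of an acyclic 8‑bromo‑9,10‑diol with a terminal C6≡C7 alkyne and the E‑C12=C13 alkene. Ring B closes first (O9→C12, Br to C13), then ring A (O10→C7, allyl to C6, trans to O).
- Bromo diol ⇐ bromide opening (inversion at C8) of a threo cis‑alkynyl epoxy alcohol ⇐ hydroxyl‑directed epoxidation of a (Z)‑enynol.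
- (Z)‑Enynol ⇐ cis‑semireduction of a silyl diynol ⇐ catalytic asymmetric addition of a silylbutadiyne to (E)‑hex‑3‑enal; this sets C10, from which every other stereocentre is relayed.

Assumption: (R,R)‑ProPhenol delivers the 5S alcohol 6 (to be checked by Mosher analysis); if the sense is opposite, (S,S)‑ProPhenol is used and nothing else changes.

## Route

Step 1
Reactants: 1 1,4‑bis(trimethylsilyl)buta‑1,3‑diyne
Product: 3 buta‑1,3‑diyn‑1‑yl(trimethyl)silane, via lithium silylbutadiynide 2 (not isolated)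
Conditions: MeLi·LiBr (1.0 equiv), Et2O, 0 °C → rt; then H2O
Reagents that add atoms: none
Why: Si–C(sp) cleavage by methyllithium (desilylative lithiation) stops after one silyl group because the acetylide 2 is inert to a second attack, and protonation gives the terminal diyne.

Step 2
Reactants: 4 (3E)‑hex‑3‑en‑1‑ol
Product: 5 (3E)‑hex‑3‑enal
Conditions: IBX (1.3 equiv), DMSO, rt; used at once
Reagents that add atoms: none
Why: IBX oxidation is neutral, so the β,γ‑alkene neither migrates into conjugation nor loses its E geometry.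

Step 3
Reactants: 5 (3E)‑hex‑3‑enal; 3 buta‑1,3‑diyn‑1‑yl(trimethyl)silane
Product: 6 (5S,7E)‑1‑(trimethylsilyl)deca‑7‑ene‑1,3‑diyn‑5‑ol
Conditions: (R,R)‑ProPhenol (20 mol %), Me2Zn (3 equiv), Ph3PO (40 mol %), toluene, 4 °C, slow addition of 5
Reagents that add atoms: none
Why: Zinc–ProPhenol catalytic asymmetric alkynylation, in which the dinuclear zinc complex binds the aldehyde and transfers the diynyl group to one carbonyl face, setting C10 (5S in 6); slow addition suppresses enolisation.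

Step 4
Reactants: 6 (5S,7E)‑1‑(trimethylsilyl)deca‑7‑ene‑1,3‑diyn‑5‑ol
Product: 8 (3Z,5S,7E)‑deca‑3,7‑dien‑1‑yn‑5‑ol, via C‑silyl enynol 7 (not isolated)
Conditions: Zn dust activated with Cu(OAc)2 and AgNO3, MeOH/H2O 1:1, 40 °C; filter; then K2CO3 (0.2 equiv), MeOH, rt
Reagents that add atoms: none
Why: Boland‑type zinc reduction adds two hydrogens syn to the hydroxyl‑activated, unsilylated triple bond only (Z alkene; silylalkyne and E alkene untouched), and carbonate in methanol then cleaves the C–Si bond (protodesilylation).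

Step 5
Reactants: 8 (3Z,5S,7E)‑deca‑3,7‑dien‑1‑yn‑5‑ol
Product: 9 (1S,3E)‑1‑[(2R,3S)‑3‑ethynyloxiran‑2‑yl]hex‑3‑en‑1‑ol
Conditions: Ti(OiPr)4 (1.2 equiv), t‑BuOOH (2 equiv, decane), 4 Å MS, CH2Cl2, −20 → 0 °C
Reagents that add atoms: tert‑butyl hydroperoxide CC(C)(C)OO
Why: Hydroxyl‑directed epoxidation through the titanium alkoxide reaches only the allylic enyne alkene, and A(1,3) strain with the cis‑alkynyl group holds H‑10 in the alkene plane so oxygen arrives syn to the hydroxyl, giving the threo cis‑epoxide (C8, C9).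

Step 6
Reactants: 9 (1S,3E)‑1‑[(2R,3S)‑3‑ethynyloxiran‑2‑yl]hex‑3‑en‑1‑ol
Product: 10 (3R,4R,5S,7E)‑3‑bromodec‑7‑en‑1‑yne‑4,5‑diol
Conditions: MgBr2·OEt2 (3 equiv), Et2O, −20 → 0 °C
Reagents that add atoms: magnesium bromide diethyl etherate [Mg+2].[Br-].[Br-].CCOCC
Why: Chelation‑assisted SN2 epoxide opening by bromide at the propargylic carbon remote from the hydroxyl proceeds with inversion, setting the C8 bromide syn (threo) to the retained C9 hydroxyl.

Step 7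
Reactants: 10 (3R,4R,5S,7E)‑3‑bromodec‑7‑en‑1‑yne‑4,5‑diol
Product: 12 (2E,3S,3aR,5R,6aS)‑3‑bromo‑5‑[(1S)‑1‑bromopropyl]‑2‑(but‑3‑en‑1‑ylidene)hexahydrofuro[3,2‑b]furan, via dibromo oxolanol 11 (not isolated)
Conditions: NBS (1.0 equiv), CH2Cl2, −20 → 0 °C; then PdCl2(MeCN)2 (10 mol %), allyl chloride (10 equiv), propylene oxide (5 equiv), THF, 0 °C → rt
Reagents that add atoms: N‑bromosuccinimide O=C1CCC(=O)N1Br; allyl chloride C=CCCl
Why: Proposed new method: NBS forms the C12–C13 bromonium ion and O9 opens it 5‑exo and anti (E alkene → 12R,13S, the side chain going trans to the cis‑disposed C8 and O10 substituents in the less crowded envelope), then PdCl2(MeCN)2 activates the terminal alkyne, O10 attacks C7 anti to palladium (5‑exo‑dig, cis fusion being the only one possible) and the (E)‑alkenylpalladium inserts allyl chloride and loses chloride by β‑elimination, which regenerates divalent palladium and places the allyl group trans to oxygen; the closest known reaction types are 5‑exo bromoetherification of 4‑alkenols and the divalent‑palladium‑catalysed cyclization–allylation of alkynoates and 2‑alkynylanilines with allyl halides.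

Step 8
Reactants: 13 bromoethene; 14 ethynyl(trimethyl)silane
Product: 15 but‑3‑en‑1‑yn‑1‑yl(trimethyl)silane
Conditions: Pd(PPh3)2Cl2 (2 mol %), CuI (4 mol %), Et2NH, THF, 0 °C → rt
Reagents that add atoms: none
Why: Sonogashira coupling (oxidative addition of zerovalent palladium to the vinyl bromide, copper acetylide transmetalation, reductive elimination) gives the enyne partner.

Step 9
Reactants: 12 (2E,3S,3aR,5R,6aS)‑3‑bromo‑5‑[(1S)‑1‑bromopropyl]‑2‑(but‑3‑en‑1‑ylidene)hexahydrofuro[3,2‑b]furan; 15 but‑3‑en‑1‑yn‑1‑yl(trimethyl)silane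
Product: 16 (2E,3S,3aR,5R,6aS)‑3‑bromo‑5‑[(1S)‑1‑bromopropyl]‑2‑[(3Z)‑6‑(trimethylsilyl)hex‑3‑en‑5‑yn‑1‑ylidene]hexahydrofuro[3,2‑b]furan
Conditions: 15 (4 equiv), RuCl2(=CHPh)(H2IMes)(PCy3) (second‑generation Grubbs catalyst, 10 mol %), 1,4‑benzoquinone (10 mol %), CH2Cl2, 40 °C
Reagents that add atoms: none
Why: Olefin cross‑metathesis of a terminal alkene with a conjugated enyne is kinetically Z‑selective (the slim alkynyl group sits syn to the alkyl chain in the ruthenacyclobutane), the trisubstituted enol ether and both bromides are inert, and the minor E isomer is removed by chromatography.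

Step 10
Reactants: 16 (2E,3S,3aR,5R,6aS)‑3‑bromo‑5‑[(1S)‑1‑bromopropyl]‑2‑[(3Z)‑6‑(trimethylsilyl)hex‑3‑en‑5‑yn‑1‑ylidene]hexahydrofuro[3,2‑b]furan
Product: 17 (2E,3S,3aR,5R,6aS)‑3‑bromo‑5‑[(1S)‑1‑bromopropyl]‑2‑[(3Z)‑hex‑3‑en‑5‑yn‑1‑ylidene]hexahydrofuro[3,2‑b]furan
Conditions: K2CO3 (0.2 equiv), MeOH, 0 °C
Reagents that add atoms: none
Why: Methanolysis of the alkynyl C–Si bond (protodesilylation) at 0 °C is much faster than substitution or elimination of the secondary bromides and leaves all stereo‑elements untouched.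

## Compound list

1 | 1,4‑bis(trimethylsilyl)buta‑1,3‑diyne | C[Si](C)(C)C#CC#C[Si](C)(C)C | starting material
2 | lithium 4‑(trimethylsilyl)buta‑1,3‑diyn‑1‑ide | [Li+].[C-]#CC#C[Si](C)(C)C | intermediate
3 | buta‑1,3‑diyn‑1‑yl(trimethyl)silane | C#CC#C[Si](C)(C)C | intermediate
4 | (3E)‑hex‑3‑en‑1‑ol | CC/C=C/CCO | starting material
5 | (3E)‑hex‑3‑enal | CC/C=C/CC=O | intermediate
6 | (5S,7E)‑1‑(trimethylsilyl)deca‑7‑ene‑1,3‑diyn‑5‑ol | C[Si](C)(C)C#CC#C[C@@H](O)C/C=C/CC | intermediate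
7 | (3Z,5S,7E)‑1‑(trimethylsilyl)deca‑3,7‑dien‑1‑yn‑5‑ol | C[Si](C)(C)C#C/C=C\[C@@H](O)C/C=C/CC | intermediate
8 | (3Z,5S,7E)‑deca‑3,7‑dien‑1‑yn‑5‑ol | C#C/C=C\[C@@H](O)C/C=C/CC | intermediate
9 | (1S,3E)‑1‑[(2R,3S)‑3‑ethynyloxiran‑2‑yl]hex‑3‑en‑1‑ol | C#C[C@@H]1O[C@@H]1[C@@H](O)C/C=C/CC | intermediate
10 | (3R,4R,5S,7E)‑3‑bromodec‑7‑en‑1‑yne‑4,5‑diol | C#C[C@@H](Br)[C@H](O)[C@@H](O)C/C=C/CC | intermediate
11 | (2R,3S,5R)‑2‑[(1R)‑1‑bromoprop‑2‑yn‑1‑yl]‑5‑[(1S)‑1‑bromopropyl]oxolan‑3‑ol | C#C[C@@H](Br)[C@@H]1O[C@@H]([C@@H](Br)CC)C[C@@H]1O | intermediate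
12 | (2E,3S,3aR,5R,6aS)‑3‑bromo‑5‑[(1S)‑1‑bromopropyl]‑2‑(but‑3‑en‑1‑ylidene)hexahydrofuro[3,2‑b]furan | C=CC/C=C1/O[C@H]2C[C@H]([C@@H](Br)CC)O[C@H]2[C@@H]1Br | intermediate
13 | bromoethene | C=CBr | starting material
14 | ethynyl(trimethyl)silane | C#C[Si](C)(C)C | starting material
15 | but‑3‑en‑1‑yn‑1‑yl(trimethyl)silane | C=CC#C[Si](C)(C)C | intermediate
16 | (2E,3S,3aR,5R,6aS)‑3‑bromo‑5‑[(1S)‑1‑bromopropyl]‑2‑[(3Z)‑6‑(trimethylsilyl)hex‑3‑en‑5‑yn‑1‑ylidene]hexahydrofuro[3,2‑b]furan | C[Si](C)(C)C#C/C=C\C/C=C1/O[C@H]2C[C@H]([C@@H](Br)CC)O[C@H]2[C@@H]1Br | intermediate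
17 | (2E,3S,3aR,5R,6aS)‑3‑bromo‑5‑[(1S)‑1‑bromopropyl]‑2‑[(3Z)‑hex‑3‑en‑5‑yn‑1‑ylidene]hexahydrofuro[3,2‑b]furan | C#C/C=C\C/C=C1/O[C@H]2C[C@H]([C@@H](Br)CC)O[C@H]2[C@@H]1Br | target

## Step count and risks

Total step count: 10. Longest linear sequence: 8 steps (4 → 17 through steps 2, 3, 4, 5, 6, 7, 9 and 10).

**Most likely to fail, first: step 7.** The trans/cis ratio at C12 in the bromoetherification is only substrate‑controlled. Allyl capture of the alkenylpalladium must beat protonolysis. Halide exchange at the C8 bromide is possible. The fallback avoids the palladium stage and the metathesis altogether; it sets out from 8 and comes back at 16. Copper‑mediated coupling (CuI, K2CO3, NaI, DMF) of the terminal alkyne of 8 with the separately prepared [(3Z)‑5‑bromopent‑3‑en‑1‑yn‑1‑yl](trimethyl)silane F1 gives the skipped enediyne alcohol (3Z,8Z,10S,12E)‑1‑(trimethylsilyl)pentadeca‑3,8,12‑triene‑1,6‑diyn‑10‑ol F2, with the whole C1–C7 unit and the Z alkene already in place. The directed epoxidation of step 5 then gives (1S,3E)‑1‑{(2R,3S)‑3‑[(4Z)‑7‑(trimethylsilyl)hept‑4‑ene‑1,6‑diyn‑1‑yl]oxiran‑2‑yl}hex‑3‑en‑1‑ol F3. MgBr2·OEt2 gives (3Z,8R,9R,10S,12E)‑8‑bromo‑1‑(trimethylsilyl)pentadeca‑3,12‑diene‑1,6‑diyne‑9,10‑diol F4. NBS closes ring B to (2R,3S,5R)‑2‑[(1R,5Z)‑1‑bromo‑8‑(trimethylsilyl)oct‑5‑ene‑2,7‑diyn‑1‑yl]‑5‑[(1S)‑1‑bromopropyl]oxolan‑3‑ol F5. Ring A is then closed by La[N(SiMe3)2]3‑catalysed hydroalkoxylation in benzene: syn insertion of the internal alkyne into the La–O bond followed by protonolysis puts C5 trans to oxygen and gives 16 directly.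

**Second: step 9.** The Z/E ratio rests on the inherent preference of enyne partners, and the skipped diene may isomerise. The fallback sets out from 12 and comes back at 16, and takes the alkene geometry from the reagent instead. Stereoretentive metathesis of 12 with the Z‑configured donor (3Z)‑1,6‑bis(trimethylsilyl)hex‑3‑ene‑1,5‑diyne F6 and the dithiolate carbene complex Ru(=CH‑C6H4‑2‑O‑iPr)(SIMes)(S2C6H2Cl2) transfers the Z geometry of the donor to C3=C4.

**Third: step 3.** The β,γ‑unsaturated aldehyde may enolise or isomerise under the zinc alkoxide conditions, and the ee rests on a catalyst‑controlled addition to an unbranched aldehyde. The fallback sets out from 5 (with acetylide 2 made as in step 1) and comes back at 6, and sets C10 by reduction instead of addition. Addition of 2 to 5 in THF at −78 °C gives racemic (7E)‑1‑(trimethylsilyl)deca‑7‑ene‑1,3‑diyn‑5‑ol F7. MnO2 oxidation gives (7E)‑1‑(trimethylsilyl)deca‑7‑ene‑1,3‑diyn‑5‑one F8. Asymmetric transfer hydrogenation with RuCl[(S,S)‑TsDPEN](p‑cymene) in i‑PrOH, whose sense for alkynyl ketones is established, gives 6.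

## Further compounds

F1 | step 7 | [(3Z)‑5‑bromopent‑3‑en‑1‑yn‑1‑yl](trimethyl)silane | C[Si](C)(C)C#C/C=C\CBr
F2 | step 7 | (3Z,8Z,10S,12E)‑1‑(trimethylsilyl)pentadeca‑3,8,12‑triene‑1,6‑diyn‑10‑ol | C[Si](C)(C)C#C/C=C\CC#C/C=C\[C@@H](O)C/C=C/CC
F3 | step 7 | (1S,3E)‑1‑{(2R,3S)‑3‑[(4Z)‑7‑(trimethylsilyl)hept‑4‑ene‑1,6‑diyn‑1‑yl]oxiran‑2‑yl}hex‑3‑en‑1‑ol | C[Si](C)(C)C#C/C=C\CC#C[C@@H]1O[C@@H]1[C@@H](O)C/C=C/CC
F4 | step 7 | (3Z,8R,9R,10S,12E)‑8‑bromo‑1‑(trimethylsilyl)pentadeca‑3,12‑diene‑1,6‑diyne‑9,10‑diol | C[Si](C)(C)C#C/C=C\CC#C[C@@H](Br)[C@H](O)[C@@H](O)C/C=C/CC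
F5 | step 7 | (2R,3S,5R)‑2‑[(1R,5Z)‑1‑bromo‑8‑(trimethylsilyl)oct‑5‑ene‑2,7‑diyn‑1‑yl]‑5‑[(1S)‑1‑bromopropyl]oxolan‑3‑ol | C[Si](C)(C)C#C/C=C\CC#C[C@@H](Br)[C@@H]1O[C@@H]([C@@H](Br)CC)C[C@@H]1O
F6 | step 9 | (3Z)‑1,6‑bis(trimethylsilyl)hex‑3‑ene‑1,5‑diyne | C[Si](C)(C)C#C/C=C\C#C[Si](C)(C)C
F7 | step 3 | (7E)‑1‑(trimethylsilyl)deca‑7‑ene‑1,3‑diyn‑5‑ol (racemic) | C[Si](C)(C)C#CC#CC(O)C/C=C/CC
F8 | step 3 | (7E)‑1‑(trimethylsilyl)deca‑7‑ene‑1,3‑diyn‑5‑one | C[Si](C)(C)C#CC#CC(=O)C/C=C/CC
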